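**Retrosynthetic overview**
1. Last C=C bond: Horner–Wadsworth–Emmons union of a pyranone phosphonate with a fully functionalised cyclohexyl dienal; the dienal comes from an enal by Wittig homologation.
2. The two acetates come from selective O-acetylation of the two secondary hydroxyls of an all-cis ring tetraol.
3. Key step: all four ring C–O bonds (C3–C6) are made in one flask by a relay syn,syn-bis-dihydroxylation of a cis-5,6-disubstituted cyclohexa-1,3-diene.
4. That diene comes from a conjugated cyclohexadienal by deconjugative α-protonation and Wittig olefination; the dienal comes from an organocatalytic Diels–Alder reaction of a silyl dienol ether with crotonaldehyde, which sets the one controlling stereocentre.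
5. Ring order: the carbocycle is formed first (step 2); the pyranone ring is made separately (lactonisation, then O-methylation) and joined last.

Convention: "ring C1–C6" means the target's cyclohexane numbering (C1 bears the side chain, C2 = CHMe, C3 = C(Me)OH, C4 = CHOAc, C5 = C(Me)OH, C6 = CHOAc); the catalyst's facial sense in step 2 is assumed to follow its established behaviour with crotonaldehyde.

**Step 1**
Reactants: 1 (E)-2-methylpent-2-enal
Product: 2 tert-butyldimethyl{[(1E,3E)-2-methylpenta-1,3-dien-1-yl]oxy}silane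
Conditions: TBSOTf (1.1 equiv), Et3N (1.5 equiv), Et2O, 0 → 23 °C
Reagents that add atoms: tert-butyldimethylsilyl trifluoromethanesulfonate (TBSOTf), CC(C)(C)[Si](C)(C)OS(=O)(=O)C(F)(F)F
Why: Soft enolisation (silyl dienol ether formation), in which TBSOTf silylates the carbonyl oxygen and Et3N removes a γ-proton to give the 1-silyloxy-1,3-diene; no stereocentre is created.

**Step 2**
Reactants: 2 tert-butyldimethyl{[(1E,3E)-2-methylpenta-1,3-dien-1-yl]oxy}silane; 3 (E)-but-2-enal (crotonaldehyde)
Product: 5 (6R)-3,5,6-trimethylcyclohexa-1,3-diene-1-carbaldehyde, via silyloxy cycloadduct 4 (not isolated)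
Conditions: (2R,5R)-5-benzyl-2-tert-butyl-3-methylimidazolidin-4-one·CF3CO2H (second-generation MacMillan catalyst, 20 mol%), CH2Cl2/H2O (19:1), −40 °C; then DBU (0.3 equiv), 0 → 23 °C
Reagents that add atoms: none
Why: Iminium-catalysed organocatalytic Diels–Alder reaction followed by E1cB loss of silanol, in which the nucleophilic C4 terminus of the silyloxy diene adds to the Si face of C3 of the crotonaldehyde iminium (the face left open by the catalyst's benzyl group), setting the methyl-bearing centre (ring C2) as 6R, while the silyloxy terminus bonds to C2 of the enal ("ortho" regiochemistry) and DBU eliminates t-BuMe2SiOH; the C5 centre of 5 is left as a mixture because it becomes sp2 in step 3.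

**Step 3**
Reactants: 5 (6R)-3,5,6-trimethylcyclohexa-1,3-diene-1-carbaldehyde; 6 2-(triphenylphosphoranylidene)propanal
Product: 8 (2E)-2-methyl-3-[(1R,6S)-3,5,6-trimethylcyclohexa-2,4-dien-1-yl]prop-2-enal, via skipped dienyl aldehyde 7 (not isolated)
Conditions: t-BuOK (1.1 equiv), THF, −78 → −30 °C; AcOH (1.2 equiv), −78 °C; then 6 (1.5 equiv), −78 → 40 °C
Reagents that add atoms: none
Why: Deconjugative kinetic α-protonation of an extended enolate followed by Wittig olefination, in which t-BuOK removes the ε-hydrogen (ring C3–H), AcOH protonates the trienolate at ring C1 anti to the adjacent pseudoaxial ring C2 methyl to give the cis aldehyde 7 with the ring diene at C3=C4/C5=C6, and the stabilised ylide converts this isomerisation-prone aldehyde at once into the (E)-enal.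

**Step 4**
Reactants: 8 (2E)-2-methyl-3-[(1R,6S)-3,5,6-trimethylcyclohexa-2,4-dien-1-yl]prop-2-enal
Product: 11 (2E)-2-methyl-3-[(1R,2S,3S,4R,5R,6S)-2,3,4,5-tetrahydroxy-3,5,6-trimethylcyclohexyl]prop-2-enal, via C3/C4 ene-diol 9 (not isolated), via C5/C6 ene-diol 10 (not isolated)
Conditions: OsO4 (5 mol%), quinuclidine (20 mol%), NMO·H2O (2.3 equiv), CH2Cl2, −20 → 23 °C
Reagents that add atoms: N-methylmorpholine N-oxide (NMO), C[N+]1([O-])CCOCC1; water, O
Why: Proposed new method: relay-directed catalytic bis-dihydroxylation — quinuclidine-ligated OsO4 (electron-rich oxo ligands, turned over by NMO·H2O in non-coordinating CH2Cl2) first adds by [3+2] osmylation to one alkene of the ring diene on the face anti to the cis ring C1/C2 substituents, the hexavalent osmium glycolate is reoxidised and hydrolysed, and the freed syn-diol then hydrogen-bonds to an oxo ligand of a second quinuclidine·OsO4 and delivers it to the same face of the remaining trisubstituted alkene, so four C–O bonds and the ring C3–C6 stereocentres form all-cis in one flask (steric bias and hydrogen bonding are matched and the electron-poor enal C=C is spared); the closest known reaction types are the Upjohn dihydroxylation and the Donohoe OsO4·TMEDA hydrogen-bond-directed dihydroxylation of allylic alcohols, neither of which has been shown as a one-pot relay on a 1,3-diene giving an all-cis 1,2,3,4-tetraol.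

**Step 5**
Reactants: 11 (2E)-2-methyl-3-[(1R,2S,3S,4R,5R,6S)-2,3,4,5-tetrahydroxy-3,5,6-trimethylcyclohexyl]prop-2-enal
Product: 12 (1S,2S,3R,4R,5S,6R)-2,4-dihydroxy-2,4,5-trimethyl-6-[(1E)-2-methyl-3-oxoprop-1-en-1-yl]cyclohexane-1,3-diyl diacetate
Conditions: Ac2O (3 equiv), pyridine, DMAP (10 mol%), CH2Cl2, 0 → 23 °C
Reagents that add atoms: acetic anhydride, CC(=O)OC(C)=O
Why: DMAP-catalysed O-acylation is selective on steric grounds for the two secondary hydroxyls (ring C4 and C6) over the two tertiary ones, installing both acetates without touching any stereocentre.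

**Step 6**
Reactants: 12 (1S,2S,3R,4R,5S,6R)-2,4-dihydroxy-2,4,5-trimethyl-6-[(1E)-2-methyl-3-oxoprop-1-en-1-yl]cyclohexane-1,3-diyl diacetate; 13 (triphenylphosphoranylidene)acetaldehyde
Product: 14 (1S,2S,3R,4R,5S,6R)-2,4-dihydroxy-2,4,5-trimethyl-6-[(1E,3E)-2-methyl-5-oxopenta-1,3-dien-1-yl]cyclohexane-1,3-diyl diacetate
Conditions: 13 (1.3 equiv), PhMe, 80 °C
Reagents that add atoms: none
Why: Wittig two-carbon homologation with the formyl-stabilised ylide under neutral conditions gives the new (E)-alkene and tolerates the acetates and the free tertiary alcohols.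

**Step 7**
Reactants: 15 ethyl 2-methyl-3-oxopentanoate; 16 N-methoxy-N-methylpropanamide
Product: 18 6-ethyl-4-hydroxy-3,5-dimethyl-2H-pyran-2-one, via triketoester 17 (not isolated)
Conditions: NaH (1.1 equiv), THF, 0 °C; n-BuLi (1.05 equiv), 0 °C; 16, −78 → 0 °C; AcOH; then DBU (1.5 equiv), reflux
Reagents that add atoms: none
Why: γ-Acylation of the β-keto ester dianion (Huckin–Weiler-type Claisen condensation) with the Weinreb amide gives the 3,5-diketo ester, whose enol oxygen lactonises onto the ester under DBU to close the 4-hydroxy-2-pyranone ring.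

**Step 8**
Reactants: 18 6-ethyl-4-hydroxy-3,5-dimethyl-2H-pyran-2-one
Product: 19 2-ethyl-6-methoxy-3,5-dimethyl-4H-pyran-4-one
Conditions: MeOTf (1.2 equiv), CH2Cl2, 23 °C; aq NaHCO3
Reagents that add atoms: methyl trifluoromethanesulfonate (MeOTf), COS(=O)(=O)C(F)(F)F
Why: O-Methylation of the lactone carbonyl oxygen by the hard electrophile MeOTf, followed by loss of the 4-OH proton, gives the 2-methoxy-4-pyranone rather than the 4-methoxy-2-pyranone.

**Step 9**
Reactants: 19 2-ethyl-6-methoxy-3,5-dimethyl-4H-pyran-4-one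
Product: 20 2-(1-bromoethyl)-6-methoxy-3,5-dimethyl-4H-pyran-4-one (racemic)
Conditions: LiN(SiMe3)2 (1.05 equiv), THF, −78 °C; cannulate into NBS (1.1 equiv), THF, −78 °C; AcOH
Reagents that add atoms: N-bromosuccinimide (NBS), O=C1CCC(=O)N1Br
Why: Vinylogous (lateral) deprotonation of the ethyl CH2, which is conjugated to the C4 carbonyl, gives a pyranylidene enolate that is brominated at carbon (electrophilic α-halogenation); the new centre is racemic and is destroyed in step 11.

**Step 10**
Reactants: 20 2-(1-bromoethyl)-6-methoxy-3,5-dimethyl-4H-pyran-4-one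
Product: 21 diethyl [1-(6-methoxy-3,5-dimethyl-4-oxo-4H-pyran-2-yl)ethyl]phosphonate (racemic)
Conditions: P(OEt)3 (5 equiv), 120 °C
Reagents that add atoms: triethyl phosphite, CCOP(OCC)OCC
Why: Michaelis–Arbuzov reaction of the activated secondary bromide (SN2 by phosphorus, then dealkylation by bromide) gives the phosphonate.

**Step 11**
Reactants: 14 (1S,2S,3R,4R,5S,6R)-2,4-dihydroxy-2,4,5-trimethyl-6-[(1E,3E)-2-methyl-5-oxopenta-1,3-dien-1-yl]cyclohexane-1,3-diyl diacetate; 21 diethyl [1-(6-methoxy-3,5-dimethyl-4-oxo-4H-pyran-2-yl)ethyl]phosphonate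
Product: 22 Amaurone B, (1S,2S,3R,4R,5S,6R)-2,4-dihydroxy-6-[(1E,3E,5E)-6-(6-methoxy-3,5-dimethyl-4-oxo-4H-pyran-2-yl)-2-methylhepta-1,3,5-trien-1-yl]-2,4,5-trimethylcyclohexane-1,3-diyl diacetate
Conditions: 21 (1.2 equiv), LiN(SiMe3)2 (1.2 equiv), THF, −78 °C; then 14, −78 → 0 °C; AcOH
Reagents that add atoms: none
Why: Horner–Wadsworth–Emmons olefination, in which the pyranone-stabilised phosphonate anion is too weakly basic to deprotonate the tertiary alcohols or attack the acetates and gives the trisubstituted (E)-alkene (pyranone trans to the chain), completing the (E,E,E)-triene.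

**Compound list**
1 | (E)-2-methylpent-2-enal | CC/C=C(\C)C=O | starting material
2 | tert-butyldimethyl{[(1E,3E)-2-methylpenta-1,3-dien-1-yl]oxy}silane | C/C=C/C(C)=C/O[Si](C)(C)C(C)(C)C | intermediate
3 | (E)-but-2-enal (crotonaldehyde) | C/C=C/C=O | starting material
4 | (6R)-2-[(tert-butyldimethylsilyl)oxy]-3,5,6-trimethylcyclohex-3-ene-1-carbaldehyde (mixture at C1, C2, C5) | O=CC1C(O[Si](C)(C)C(C)(C)C)C(C)=CC(C)[C@H]1C | intermediate
5 | (6R)-3,5,6-trimethylcyclohexa-1,3-diene-1-carbaldehyde (C5 epimers) | O=CC1=CC(C)=CC(C)[C@H]1C | intermediate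
6 | 2-(triphenylphosphoranylidene)propanal | CC(C=O)=P(c1ccccc1)(c1ccccc1)c1ccccc1 | starting material
7 | (1S,6S)-3,5,6-trimethylcyclohexa-2,4-diene-1-carbaldehyde | O=C[C@@H]1[C@H](C)C(C)=CC(C)=C1 | intermediate
8 | (2E)-2-methyl-3-[(1R,6S)-3,5,6-trimethylcyclohexa-2,4-dien-1-yl]prop-2-enal | O=C/C(C)=C/[C@@H]1[C@H](C)C(C)=CC(C)=C1 | intermediate
9 | (2E)-3-[(1R,4S,5R,6S)-4,5-dihydroxy-3,5,6-trimethylcyclohex-2-en-1-yl]-2-methylprop-2-enal | O=C/C(C)=C/[C@@H]1[C@H](C)[C@@](C)(O)[C@@H](O)C(C)=C1 | intermediate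
10 | (2E)-3-[(1R,2S,5R,6S)-5,6-dihydroxy-2,3,5-trimethylcyclohex-3-en-1-yl]-2-methylprop-2-enal | O=C/C(C)=C/[C@@H]1[C@H](C)C(C)=C[C@@](C)(O)[C@H]1O | intermediate
11 | (2E)-2-methyl-3-[(1R,2S,3S,4R,5R,6S)-2,3,4,5-tetrahydroxy-3,5,6-trimethylcyclohexyl]prop-2-enal | O=C/C(C)=C/[C@@H]1[C@H](C)[C@@](C)(O)[C@@H](O)[C@@](C)(O)[C@H]1O | intermediate
12 | (1S,2S,3R,4R,5S,6R)-2,4-dihydroxy-2,4,5-trimethyl-6-[(1E)-2-methyl-3-oxoprop-1-en-1-yl]cyclohexane-1,3-diyl diacetate | O=C/C(C)=C/[C@@H]1[C@H](C)[C@@](C)(O)[C@@H](OC(C)=O)[C@@](C)(O)[C@H]1OC(C)=O | intermediate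
13 | (triphenylphosphoranylidene)acetaldehyde | O=CC=P(c1ccccc1)(c1ccccc1)c1ccccc1 | starting material
14 | (1S,2S,3R,4R,5S,6R)-2,4-dihydroxy-2,4,5-trimethyl-6-[(1E,3E)-2-methyl-5-oxopenta-1,3-dien-1-yl]cyclohexane-1,3-diyl diacetate | O=C/C=C/C(C)=C/[C@@H]1[C@H](C)[C@@](C)(O)[C@@H](OC(C)=O)[C@@](C)(O)[C@H]1OC(C)=O | intermediate
15 | ethyl 2-methyl-3-oxopentanoate (racemic) | CCC(=O)C(C)C(=O)OCC | starting material
16 | N-methoxy-N-methylpropanamide | CCC(=O)N(C)OC | starting material
17 | ethyl 2,4-dimethyl-3,5-dioxoheptanoate | CCC(=O)C(C)C(=O)C(C)C(=O)OCC | intermediate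
18 | 6-ethyl-4-hydroxy-3,5-dimethyl-2H-pyran-2-one | CCc1oc(=O)c(C)c(O)c1C | intermediate
19 | 2-ethyl-6-methoxy-3,5-dimethyl-4H-pyran-4-one | CCc1oc(OC)c(C)c(=O)c1C | intermediate
20 | 2-(1-bromoethyl)-6-methoxy-3,5-dimethyl-4H-pyran-4-one (racemic) | CC(Br)c1oc(OC)c(C)c(=O)c1C | intermediate
21 | diethyl [1-(6-methoxy-3,5-dimethyl-4-oxo-4H-pyran-2-yl)ethyl]phosphonate (racemic) | CCOP(=O)(OCC)C(C)c1oc(OC)c(C)c(=O)c1C | intermediate
22 | Amaurone B | COc1oc(/C(C)=C/C=C/C(C)=C/[C@@H]2[C@H](C)[C@@](C)(O)[C@@H](OC(C)=O)[C@@](C)(O)[C@H]2OC(C)=O)c(C)c(=O)c1C | target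

**Step count and risks**
Total steps: 11. Longest linear sequence: 7 (steps 1–6 and 11); the pyranone branch is steps 7–10 and joins at step 11.

Three steps most likely to fail:

Step 4 (the proposed new relay bis-dihydroxylation). Risks are poor osmium turnover in CH2Cl2, wrong-face addition in the second osmylation, or attack on the enal. Fallback with known chemistry, setting out from 8 and returning at 11: sensitised photooxygenation (O2, tetraphenylporphyrin, hν, CH2Cl2, −78 °C) adds singlet oxygen by [4+2] across the ring diene anti to the ring C1/C2 substituents to give the endoperoxide F1. Thiourea in MeOH at 23 °C cleaves the O–O bond to the cis-1,4-ene-diol F2. Stoichiometric OsO4·TMEDA (CH2Cl2, −78 °C), held by hydrogen bonds to both allylic hydroxyls, then adds to the same face to give the osmate ester F3, which aqueous Na2SO3 hydrolyses to tetraol 11.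

Step 3 (deconjugation and Wittig reaction on a sensitive aldehyde). Risks are γ- or ε-protonation back to 5 and reconjugation of 7 during olefination. Fallback, setting out from 5 and returning at 7: Pinnick oxidation (NaClO2, NaH2PO4, 2-methylbut-2-ene, t-BuOH/H2O) gives the dienoic acid F4. MeI/K2CO3 in DMF gives the methyl ester F5. The textbook ester deconjugation (LiN(i-Pr)2, HMPA, THF, −78 °C, then AcOH) gives the cis skipped ester F6. i-Bu2AlH (1.0 equiv, CH2Cl2, −78 °C) then gives aldehyde 7 in the flask, which is olefinated at once with 6 as in step 3 to give 8.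

Step 2 (organocatalytic cycloaddition of a hindered silyloxy diene with a β-substituted enal). Risks are an open-chain Mukaiyama–Michael adduct, diene hydrolysis, or low enantioselectivity. Fallback, setting out from 2 and returning at 4 (then 5): (R)-4-benzyloxazolidin-2-one is N-acylated with (E)-but-2-enoyl chloride (n-BuLi, THF, −78 °C) to give the crotonyl imide F7. An Et2AlCl-promoted (1.4 equiv, CH2Cl2, −78 °C) auxiliary-controlled Diels–Alder reaction with 2, in which the diene adds anti to the benzyl group of the chelated s-cis imide, gives the cycloadduct imide F8. LiBH4 (THF, 1 equiv H2O, 0 °C) removes the auxiliary to give the primary alcohol F9. Dess–Martin periodinane (CH2Cl2, NaHCO3) gives aldehyde 4, which DBU converts to 5 as in step 2.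

**Further compounds**
F1 | step 4 | (2E)-2-methyl-3-[4,6,8-trimethyl-2,3-dioxabicyclo[2.2.2]oct-5-en-7-yl]prop-2-enal, peroxide bridge anti to the cis C7/C8 substituents | O=C/C(C)=C/[C@@H]1[C@H](C)[C@]2(C)C=C(C)[C@H]1OO2
F2 | step 4 | (2E)-3-[(1R,2S,5R,6S)-2,5-dihydroxy-3,5,6-trimethylcyclohex-3-en-1-yl]-2-methylprop-2-enal | O=C/C(C)=C/[C@@H]1[C@H](C)[C@@](C)(O)C=C(C)[C@H]1O
F3 | step 4 | dioxo(N,N,N',N'-tetramethylethane-1,2-diamine)osmium ring-C4,C5-diolate of tetraol 11 (hexavalent osmium ester) | O=C/C(C)=C/[C@@H]1[C@H](C)[C@@](C)(O)[C@H]2O[Os-2]3(=O)(=O)([N+](C)(C)CC[N+]3(C)C)O[C@@]2(C)[C@H]1O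
F4 | step 3 | (6R)-3,5,6-trimethylcyclohexa-1,3-diene-1-carboxylic acid (C5 epimers) | O=C(O)C1=CC(C)=CC(C)[C@H]1C
F5 | step 3 | methyl (6R)-3,5,6-trimethylcyclohexa-1,3-diene-1-carboxylate (C5 epimers) | COC(=O)C1=CC(C)=CC(C)[C@H]1C
F6 | step 3 | methyl (1S,6S)-3,5,6-trimethylcyclohexa-2,4-diene-1-carboxylate | COC(=O)[C@@H]1[C@H](C)C(C)=CC(C)=C1
F7 | step 2 | (4R)-4-benzyl-3-[(2E)-but-2-enoyl]-1,3-oxazolidin-2-one | C/C=C/C(=O)N1C(=O)OC[C@H]1Cc1ccccc1
F8 | step 2 | (4R)-4-benzyl-3-{[(6R)-2-[(tert-butyldimethylsilyl)oxy]-3,5,6-trimethylcyclohex-3-en-1-yl]carbonyl}-1,3-oxazolidin-2-one (mixture at ring C1, C2, C5) | O=C(C1C(O[Si](C)(C)C(C)(C)C)C(C)=CC(C)[C@H]1C)N1C(=O)OC[C@H]1Cc1ccccc1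
F9 | step 2 | {(6R)-2-[(tert-butyldimethylsilyl)oxy]-3,5,6-trimethylcyclohex-3-en-1-yl}methanol (mixture at C1, C2, C5) | OCC1C(O[Si](C)(C)C(C)(C)C)C(C)=CC(C)[C@H]1C
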